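**Plan**

- Numbering (germacrane): ring C1–C10 with C2 = ketone, C4=C5 (C15 = CH2OAc on C4), C6 = lactone carbinol, C7, C8 = acetoxy carbinol, C10=C14 exocyclic; C11(=C13)–C12 is the lactone unit. The target is (6R,7R,8S), with C4=C5 trans in the ring (4Z by CIP).
- Cuts: C2=O back to C2–OH; ring bond C1–C2 (allylchromium + aldehyde); C6–C7 together with the lactone C–O (2-alkoxycarbonyl allylboration); C8–C9 (catalytic asymmetric allylation). C9–C10(=C14)–C1 comes from one conjunctive 2-(chloromethyl)allyl stannane used at both ends ([7+3] ring construction).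
- Forward: Keck allylation (C8–C9), then alkynoate, then E-crotyl-type allylboronate; union with a Z-enal (C2–C6, C15) gives the open-chain trans-lactone; the surviving allylic chloride closes the ten-membered ring on the C2 aldehyde; the ketone is formed last.
- Stereochemistry: C8 from (S)-BINOL/Ti catalysis; C7 and C6 relayed from C8 in one allylboration (chair transition state plus A(1,3) strain); C4=C5 geometry from chelate-controlled carbomagnesiation; the C2 carbinol is erased.
- Enabling feature: C10 carries the exocyclic methylene C14 and two CH2 neighbours (C9, C1), so the allyl termini C1 and C14 are equivalent and closure at C1–C2 has no regio- or alkene-geometry issue. C2 lies β,γ to both C10=C14 and C4=C5, so the labile skipped dienone stays a homoallylic alcohol until the last, neutral step.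

Key step: step 14

Assumption: stannane 11 is not taken as commercial and is made in step 4; Grignard reagent 2 is used as its commercial THF solution.

**Route**

Step 1
Reactants: 1 prop-2-yn-1-ol; 2 (1,3-dioxolan-2-ylmethyl)magnesium bromide
Product: 4 (2Z)-2-(1,3-dioxolan-2-ylmethyl)-3-iodoprop-2-en-1-ol, via vinylmagnesium chelate 3 (not isolated)
Conditions: 2 (2.5 equiv), CuI (10 mol %), THF, −10 °C → rt; then I2, −78 → 0 °C; H2O
Reagents that add atoms: iodine, II
Why: Copper-catalysed anti-carbomagnesiation of the propargylic alkoxide should put the acetal-bearing carbon on the internal alkyne carbon and magnesium on the terminal carbon, chelated cis to CH2O, so that iodinolysis with retention fixes C15–O cis to the future C6 (the trans-in-ring C4=C5 geometry).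

Step 2
Reactants: 4 (2Z)-2-(1,3-dioxolan-2-ylmethyl)-3-iodoprop-2-en-1-ol
Product: 5 tert-butyl{[(2Z)-2-(1,3-dioxolan-2-ylmethyl)-3-iodoprop-2-en-1-yl]oxy}dimethylsilane
Conditions: TBSCl, imidazole, DMF, 0 °C → rt
Reagents that add atoms: tert-butyldimethylsilyl chloride, CC(C)(C)[Si](C)(C)Cl
Why: Standard imidazole-promoted O-silylation masks the C15 hydroxyl for the organolithium step.

Step 3
Reactants: 5 tert-butyl{[(2Z)-2-(1,3-dioxolan-2-ylmethyl)-3-iodoprop-2-en-1-yl]oxy}dimethylsilane
Product: 7 (2Z)-4-[(tert-butyldimethylsilyl)oxy]-3-(1,3-dioxolan-2-ylmethyl)but-2-enal, via vinyllithium 6 (not isolated)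
Conditions: t-BuLi (2.1 equiv), Et2O, −78 °C; DMF, −78 → 0 °C; H2O
Reagents that add atoms: N,N-dimethylformamide, CN(C)C=O
Why: Iodine–lithium exchange with retention of alkene geometry followed by formylation of the vinyllithium with DMF should give the Z-enal with C6 cis to C15, and diethyl ether at −78 °C should suppress 1,4 O→C silyl migration.

Step 4
Reactants: 8 3-chloro-2-(chloromethyl)prop-1-ene; 9 tributylstannane
Product: 11 tributyl[2-(chloromethyl)prop-2-en-1-yl]stannane, via tributylstannyllithium 10 (not isolated)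
Conditions: LDA (1.0 equiv), THF, 0 °C; then 8 (3 equiv), −78 → 0 °C
Reagents that add atoms: none
Why: SN2 (or the constitutionally identical SN2′) displacement of one allylic chloride by the stannyl anion gives the bifunctional 2-methylenepropane-1,3-diyl reagent, with excess dichloride suppressing double substitution.

Step 5
Reactants: 12 3-(trimethylsilyl)prop-2-ynal; 11 tributyl[2-(chloromethyl)prop-2-en-1-yl]stannane
Product: 13 (3S)-5-(chloromethyl)-1-(trimethylsilyl)hex-5-en-1-yn-3-ol
Conditions: (S)-BINOL (20 mol %), Ti(OiPr)4 (10 mol %), 4 Å MS, CH2Cl2, −20 °C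
Reagents that add atoms: none
Why: Keck catalytic asymmetric allylation, in which the (S)-BINOL–Ti(IV) Lewis acid should direct the allylstannane (SE2′, degenerate for the 2-substituted allyl unit) to the Si face of the ynal and so set C8 as S.

Step 6
Reactants: 13 (3S)-5-(chloromethyl)-1-(trimethylsilyl)hex-5-en-1-yn-3-ol
Product: 14 tert-butyl{[(3S)-5-(chloromethyl)-1-(trimethylsilyl)hex-5-en-1-yn-3-yl]oxy}dimethylsilane
Conditions: TBSOTf, 2,6-lutidine, CH2Cl2, −78 → 0 °C
Reagents that add atoms: tert-butyldimethylsilyl trifluoromethanesulfonate, CC(C)(C)[Si](C)(C)OS(=O)(=O)C(F)(F)F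
Why: Silyl triflate silylation installs the bulky non-chelating group that later shields one face of C7 and prevents alkoxide attack on the allylic chloride.

Step 7
Reactants: 14 tert-butyl{[(3S)-5-(chloromethyl)-1-(trimethylsilyl)hex-5-en-1-yn-3-yl]oxy}dimethylsilane
Product: 15 tert-butyl{[(3S)-5-(chloromethyl)hex-5-en-1-yn-3-yl]oxy}dimethylsilane
Conditions: K2CO3 (0.2 equiv), MeOH, 0 °C
Reagents that add atoms: none
Why: Carbonate-catalysed methanolysis of the alkynyl C–Si bond (protodesilylation) is selective over the silyl ether and should be fast enough at 0 °C to spare the allylic chloride.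

Step 8
Reactants: 15 tert-butyl{[(3S)-5-(chloromethyl)hex-5-en-1-yn-3-yl]oxy}dimethylsilane
Product: 17 methyl (4S)-4-[(tert-butyldimethylsilyl)oxy]-6-(chloromethyl)hept-6-en-2-ynoate, via lithium acetylide 16 (not isolated)
Conditions: n-BuLi, THF, −78 °C; ClCO2Me, −78 → −20 °C
Reagents that add atoms: methyl chloroformate, COC(=O)Cl
Why: Deprotonation of the terminal alkyne and C-acylation of the acetylide with the chloroformate introduces C12 and gives the alkynoate.

Step 9
Reactants: 17 methyl (4S)-4-[(tert-butyldimethylsilyl)oxy]-6-(chloromethyl)hept-6-en-2-ynoate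
Product: 19 methyl (2Z,4S)-4-[(tert-butyldimethylsilyl)oxy]-6-(chloromethyl)-2-[(4,4,5,5-tetramethyl-1,3,2-dioxaborolan-2-yl)methyl]hepta-2,6-dienoate, via vinylalane 18 (not isolated)
Conditions: DIBAL-H (1.2 equiv), HMPA, THF, 0 °C; then ICH2Bpin, 0 °C → rt
Reagents that add atoms: 2-(iodomethyl)-4,4,5,5-tetramethyl-1,3,2-dioxaborolane, ICB1OC(C)(C)C(C)(C)O1
Why: Conjugate hydroalumination of the alkynoate by the DIBAL-H–HMPA complex is a syn addition that places aluminium on C11 cis to H7, and C-alkylation of this α-alumino enoate with retention gives the 2-alkoxycarbonyl allylboronate with CH2B trans to the C8 branch (E-crotyl type).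

Step 10
Reactants: 7 (2Z)-4-[(tert-butyldimethylsilyl)oxy]-3-(1,3-dioxolan-2-ylmethyl)but-2-enal; 19 methyl (2Z,4S)-4-[(tert-butyldimethylsilyl)oxy]-6-(chloromethyl)-2-[(4,4,5,5-tetramethyl-1,3,2-dioxaborolan-2-yl)methyl]hepta-2,6-dienoate
Product: 21 (4S,5R)-4-[(1S)-1-(tert-butyldimethylsilyloxy)-3-(chloromethyl)but-3-en-1-yl]-5-[(1Z)-3-(tert-butyldimethylsilyloxy)-2-(1,3-dioxolan-2-ylmethyl)prop-1-en-1-yl]-3-methylideneoxolan-2-one, via borate adduct 20 (not isolated)
Conditions: Sc(OTf)3 (10 mol %), toluene, −78 °C → rt; then PPTS (cat.), rt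
Reagents that add atoms: none
Why: Lewis-acid-catalysed carbonyl allylboration through a closed chair transition state with the aldehyde substituent and the C8 branch both equatorial should give the anti C6/C7 relationship (trans-lactone after acid-promoted lactonisation), while A(1,3) strain between C8 and the cis CO2Me group holds H8 in the alkene plane so that the aldehyde should approach C7 anti to the OTBS group, relaying C8 (S) to C7 and C6.

Step 11
Reactants: 21 (4S,5R)-4-[(1S)-1-(tert-butyldimethylsilyloxy)-3-(chloromethyl)but-3-en-1-yl]-5-[(1Z)-3-(tert-butyldimethylsilyloxy)-2-(1,3-dioxolan-2-ylmethyl)prop-1-en-1-yl]-3-methylideneoxolan-2-one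
Product: 22 (4R,5R)-4-[(1S)-3-(chloromethyl)-1-hydroxybut-3-en-1-yl]-5-[(1Z)-3-hydroxy-2-(1,3-dioxolan-2-ylmethyl)prop-1-en-1-yl]-3-methylideneoxolan-2-one
Conditions: HF·pyridine, THF, 0 °C → rt
Reagents that add atoms: none
Why: Fluoride-mediated cleavage of both silyl ethers under mildly acidic conditions should leave the dioxolane, the allylic chloride and the α-methylene lactone intact.

Step 12
Reactants: 22 (4R,5R)-4-[(1S)-3-(chloromethyl)-1-hydroxybut-3-en-1-yl]-5-[(1Z)-3-hydroxy-2-(1,3-dioxolan-2-ylmethyl)prop-1-en-1-yl]-3-methylideneoxolan-2-one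
Product: 23 (4R,5R)-4-[(1S)-1-acetoxy-3-(chloromethyl)but-3-en-1-yl]-5-[(1Z)-3-acetoxy-2-(1,3-dioxolan-2-ylmethyl)prop-1-en-1-yl]-3-methylideneoxolan-2-one
Conditions: Ac2O, Et3N, DMAP (5 mol %), CH2Cl2, 0 °C
Reagents that add atoms: acetic anhydride, CC(=O)OC(C)=O
Why: DMAP-catalysed acetylation installs both acetates of the target (C15 and C8) in one operation before the aldehyde is released and before the free C8 hydroxyl can translactonise.

Step 13
Reactants: 23 (4R,5R)-4-[(1S)-1-acetoxy-3-(chloromethyl)but-3-en-1-yl]-5-[(1Z)-3-acetoxy-2-(1,3-dioxolan-2-ylmethyl)prop-1-en-1-yl]-3-methylideneoxolan-2-one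
Product: 24 (4R,5R)-4-[(1S)-1-acetoxy-3-(chloromethyl)but-3-en-1-yl]-5-[(1Z)-2-(acetoxymethyl)-4-oxobut-1-en-1-yl]-3-methylideneoxolan-2-one
Conditions: PPTS (0.2 equiv), acetone–H2O (10:1), 45 °C; used at once
Reagents that add atoms: water, O
Why: Mild acid-catalysed acetal hydrolysis releases the β,γ-unsaturated C2 aldehyde, which is carried on crude to avoid migration of C4=C5 into conjugation.

Step 14
Reactants: 24 (4R,5R)-4-[(1S)-1-acetoxy-3-(chloromethyl)but-3-en-1-yl]-5-[(1Z)-2-(acetoxymethyl)-4-oxobut-1-en-1-yl]-3-methylideneoxolan-2-one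
Product: 26 (6R,7R,8S)-8,15-diacetoxy-2-hydroxygermacra-4,10(14),11(13)-trien-12,6-olide (both C2 epimers), via allylchromium 25 (not isolated)
Conditions: CrCl2 (10 equiv), NaI (0.2 equiv), THF–DMF (4:1), slow addition of 24 to 2 mM, rt; H2O
Reagents that add atoms: none
Why: Cr(II) reduces the allylic chloride (through the iodide formed in situ) to an allylchromium(III) species that adds through its γ-carbon to the C2 aldehyde in a six-membered chair-like Cr–O transition state, i.e. an intramolecular Nozaki–Hiyama–Kishi allylation of the kind already used to close ten-membered germacrane rings from ω-formyl allylic halides. The ten-membered carbocycle is closed at C1–C2 by a 10-exo-trig addition to the carbonyl group. The only new stereocentre is the C2 carbinol, which is left uncontrolled on purpose because step 15 converts it into the ketone. The selectivities that usually trouble such closures, α- versus γ-attack and the geometry of the transposed alkene, do not arise because C10 carries two CH2 groups (C1 and C14), so both modes give the same 10(14)-exo-methylene 2-ol. Chemoselectivity rests on the inertness of allylchromium(III) towards the lactone, the acrylate and the acetates, and cyclisation over oligomerisation should be favoured by high dilution and by the conformational restriction from the trans-lactone and the trisubstituted alkene. C6, C7 and C8 are not touched.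

Step 15
Reactants: 26 (6R,7R,8S)-8,15-diacetoxy-2-hydroxygermacra-4,10(14),11(13)-trien-12,6-olide (both C2 epimers)
Product: 27 (6R,7R,8S)-8,15-diacetoxy-2-oxogermacra-4,10(14),11(13)-trien-12,6-olide (CNP0183179.1)
Conditions: Dess–Martin periodinane (1.5 equiv), NaHCO3 (5 equiv), CH2Cl2, 0 °C → rt
Reagents that add atoms: none
Why: Dess–Martin oxidation under bicarbonate buffering converts both C2 epimers into the ketone without base or strong acid, so C4=C5 and C10=C14 should stay out of conjugation.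

**Compound list**

1 | prop-2-yn-1-ol | C#CCO | starting material
2 | (1,3-dioxolan-2-ylmethyl)magnesium bromide | Br[Mg]CC1OCCO1 | starting material
3 | bromomagnesium (2Z)-3-(bromomagnesio)-2-(1,3-dioxolan-2-ylmethyl)prop-2-en-1-olate (vinylmagnesium chelate, Mg cis to CH2O) | O1CCOC1C/C(CO[Mg]Br)=C/[Mg]Br | intermediate (not isolated)
4 | (2Z)-2-(1,3-dioxolan-2-ylmethyl)-3-iodoprop-2-en-1-ol (I cis to CH2OH) | O1CCOC1C/C(CO)=C/I | intermediate
5 | tert-butyl{[(2Z)-2-(1,3-dioxolan-2-ylmethyl)-3-iodoprop-2-en-1-yl]oxy}dimethylsilane | O1CCOC1C/C(CO[Si](C)(C)C(C)(C)C)=C/I | intermediate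
6 | (Z)-vinyllithium from 5 (Li in place of I) | O1CCOC1C/C(CO[Si](C)(C)C(C)(C)C)=C/[Li] | intermediate (not isolated)
7 | (2Z)-4-[(tert-butyldimethylsilyl)oxy]-3-(1,3-dioxolan-2-ylmethyl)but-2-enal (CHO cis to CH2OTBS) | O1CCOC1C/C(CO[Si](C)(C)C(C)(C)C)=C/C=O | intermediate
8 | 3-chloro-2-(chloromethyl)prop-1-ene | C=C(CCl)CCl | starting material
9 | tributylstannane | CCCC[SnH](CCCC)CCCC | starting material
10 | tributylstannyllithium | [Li][Sn](CCCC)(CCCC)CCCC | intermediate (not isolated)
11 | tributyl[2-(chloromethyl)prop-2-en-1-yl]stannane | C=C(CCl)C[Sn](CCCC)(CCCC)CCCC | intermediate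
12 | 3-(trimethylsilyl)prop-2-ynal | C[Si](C)(C)C#CC=O | starting material
13 | (3S)-5-(chloromethyl)-1-(trimethylsilyl)hex-5-en-1-yn-3-ol | C[Si](C)(C)C#C[C@@H](O)CC(=C)CCl | intermediate
14 | tert-butyl{[(3S)-5-(chloromethyl)-1-(trimethylsilyl)hex-5-en-1-yn-3-yl]oxy}dimethylsilane | C[Si](C)(C)C#C[C@@H](O[Si](C)(C)C(C)(C)C)CC(=C)CCl | intermediate
15 | tert-butyl{[(3S)-5-(chloromethyl)hex-5-en-1-yn-3-yl]oxy}dimethylsilane | C#C[C@@H](O[Si](C)(C)C(C)(C)C)CC(=C)CCl | intermediate
16 | lithium acetylide of 15 | [Li]C#C[C@@H](O[Si](C)(C)C(C)(C)C)CC(=C)CCl | intermediate (not isolated)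
17 | methyl (4S)-4-[(tert-butyldimethylsilyl)oxy]-6-(chloromethyl)hept-6-en-2-ynoate | COC(=O)C#C[C@@H](O[Si](C)(C)C(C)(C)C)CC(=C)CCl | intermediate
18 | methyl (2E,4S)-4-[(tert-butyldimethylsilyl)oxy]-6-(chloromethyl)-2-(diisobutylalumanyl)hepta-2,6-dienoate (Al cis to H-3) | COC(=O)/C(=C\[C@@H](O[Si](C)(C)C(C)(C)C)CC(=C)CCl)[Al](CC(C)C)CC(C)C | intermediate (not isolated)
19 | methyl (2Z,4S)-4-[(tert-butyldimethylsilyl)oxy]-6-(chloromethyl)-2-[(4,4,5,5-tetramethyl-1,3,2-dioxaborolan-2-yl)methyl]hepta-2,6-dienoate (CH2B trans to C-4) | COC(=O)/C(CB1OC(C)(C)C(C)(C)O1)=C\[C@@H](O[Si](C)(C)C(C)(C)C)CC(=C)CCl | intermediate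
20 | methyl (5Z)-6-[(tert-butyldimethylsilyloxy)methyl]-7-(1,3-dioxolan-2-yl)-2-methylidene-4-[(4,4,5,5-tetramethyl-1,3,2-dioxaborolan-2-yl)oxy]-3-[(1S)-1-(tert-butyldimethylsilyloxy)-3-(chloromethyl)but-3-en-1-yl]hept-5-enoate (open-chain anti adduct, configuration at C-3/C-4 as in 21) | O1CCOC1C/C(CO[Si](C)(C)C(C)(C)C)=C/[C@@H](OB2OC(C)(C)C(C)(C)O2)[C@H](C(=C)C(=O)OC)[C@@H](O[Si](C)(C)C(C)(C)C)CC(=C)CCl | intermediate (not isolated)
21 | (4S,5R)-4-[(1S)-1-(tert-butyldimethylsilyloxy)-3-(chloromethyl)but-3-en-1-yl]-5-[(1Z)-3-(tert-butyldimethylsilyloxy)-2-(1,3-dioxolan-2-ylmethyl)prop-1-en-1-yl]-3-methylideneoxolan-2-one | O1CCOC1C/C(CO[Si](C)(C)C(C)(C)C)=C/[C@H]2OC(=O)C(=C)[C@@H]2[C@@H](O[Si](C)(C)C(C)(C)C)CC(=C)CCl | intermediate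
22 | (4R,5R)-4-[(1S)-3-(chloromethyl)-1-hydroxybut-3-en-1-yl]-5-[(1Z)-3-hydroxy-2-(1,3-dioxolan-2-ylmethyl)prop-1-en-1-yl]-3-methylideneoxolan-2-one | O1CCOC1C/C(CO)=C/[C@H]2OC(=O)C(=C)[C@@H]2[C@@H](O)CC(=C)CCl | intermediate
23 | (4R,5R)-4-[(1S)-1-acetoxy-3-(chloromethyl)but-3-en-1-yl]-5-[(1Z)-3-acetoxy-2-(1,3-dioxolan-2-ylmethyl)prop-1-en-1-yl]-3-methylideneoxolan-2-one | O1CCOC1C/C(COC(C)=O)=C/[C@H]2OC(=O)C(=C)[C@@H]2[C@@H](OC(C)=O)CC(=C)CCl | intermediate
24 | (4R,5R)-4-[(1S)-1-acetoxy-3-(chloromethyl)but-3-en-1-yl]-5-[(1Z)-2-(acetoxymethyl)-4-oxobut-1-en-1-yl]-3-methylideneoxolan-2-one | O=CC/C(COC(C)=O)=C/[C@H]1OC(=O)C(=C)[C@@H]1[C@@H](OC(C)=O)CC(=C)CCl | intermediate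
25 | allylchromium(III) dichloride from 24 (CrCl2 in place of Cl) | O=CC/C(COC(C)=O)=C/[C@H]1OC(=O)C(=C)[C@@H]1[C@@H](OC(C)=O)CC(=C)C[Cr](Cl)Cl | intermediate (not isolated)
26 | (6R,7R,8S)-8,15-diacetoxy-2-hydroxygermacra-4,10(14),11(13)-trien-12,6-olide, C4=C5 trans in the ring, C2 not defined (both epimers) | C=C1CC(O)C/C(COC(C)=O)=C/[C@H]2OC(=O)C(=C)[C@@H]2[C@@H](OC(C)=O)C1 | intermediate
27 | (6R,7R,8S)-8,15-diacetoxy-2-oxogermacra-4,10(14),11(13)-trien-12,6-olide, C4=C5 trans in the ring (4Z by CIP) | C=C1CC(=O)C/C(COC(C)=O)=C/[C@H]2OC(=O)C(=C)[C@@H]2[C@@H](OC(C)=O)C1 | target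

**Step count and risks**

Total steps: 15. Longest linear sequence: 12 (steps 4–9, then 10–15).

Steps most likely to fail:

Step 14. Intermolecular coupling (oligomerisation) may outrun closure of the ten-membered ring, and the β,γ-unsaturated aldehyde may enolise or conjugate at Cr(III). The fallback replaces the reductive chromium closure by a Lewis-acid Hosomi–Sakurai closure. It sets out from 23. Palladium-catalysed silylation of the allylic chloride with hexamethyldisilane (Pd(dba)2, LiCl, DMF, rt; again regiochemically degenerate, and the allylic chloride should ionise far faster than the allylic acetate or lactone) would give the allylsilane acetal F1. Acetal hydrolysis as in step 13 would give the allylsilane aldehyde F2. BF3·OEt2 in CH2Cl2 at −78 °C under high dilution would then close the ring by SE2′ attack on the aldehyde and return to the route at 26.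

Step 10. Facial discrimination at C7 relative to C8 may be incomplete, because the A(1,3) model (attack anti to OTBS) competes with a preference for attack anti to the alkyl branch. The Lewis acid may also equilibrate the enal geometry. The fallback reverses the relay: C6/C7 are set by catalyst control and C8 last. It sets out from 7.
- Commercial methyl 4,4-dimethoxybut-2-ynoate would be hydroaluminated as in step 9 to the vinylalane F3 and alkylated with ICH2Bpin to the achiral boronate F4.
- Allylboration of 7 with F4 under chiral phosphoric acid catalysis would give the borate adduct F5 and, after PPTS, the trans-lactone dimethyl acetal F6. The TRIP enantiomer is the one that delivers the allyl unit to the Si face of the aldehyde, expected to be the (S)-acid by analogy with aryl aldehydes.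
- Selective hydrolysis of the acyclic acetal (oxalic acid on wet silica gel, CH2Cl2) would give the C8 aldehyde F7.
- Keck allylation of F7 with 11 and (S)-BINOL/Ti(OiPr)4 would give the C8 carbinol F8 under catalyst control.
- HF·pyridine then returns to the route at 22.

Step 1. The acetal Grignard reagent may undergo ring-opening β-elimination, or the copper-catalysed carbometalation may be sluggish. The fallback builds the same Z-enal from a butenolide whose ring locks C15–O cis to C6. It sets out from 2.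
- Transmetalation of 2 with ZnBr2 would give the organozinc F9.
- Negishi coupling of F9 with commercial 4-bromofuran-2(5H)-one (Pd(PPh3)4, THF) would give the butenolide F10.
- Aminolysis with N,O-dimethylhydroxylamine hydrochloride and i-PrMgCl would give the Z-hydroxy Weinreb amide F11.
- Silylation (TBSCl, imidazole) would give the silyl ether amide F12.
- DIBAL-H at −78 °C returns to the route at 7.

**Further compounds**

F1 | step 14 | (4R,5R)-4-{(1S)-1-acetoxy-3-[(trimethylsilyl)methyl]but-3-en-1-yl}-5-[(1Z)-3-acetoxy-2-(1,3-dioxolan-2-ylmethyl)prop-1-en-1-yl]-3-methylideneoxolan-2-one | O1CCOC1C/C(COC(C)=O)=C/[C@H]2OC(=O)C(=C)[C@@H]2[C@@H](OC(C)=O)CC(=C)C[Si](C)(C)C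
F2 | step 14 | (4R,5R)-4-{(1S)-1-acetoxy-3-[(trimethylsilyl)methyl]but-3-en-1-yl}-5-[(1Z)-2-(acetoxymethyl)-4-oxobut-1-en-1-yl]-3-methylideneoxolan-2-one | O=CC/C(COC(C)=O)=C/[C@H]1OC(=O)C(=C)[C@@H]1[C@@H](OC(C)=O)CC(=C)C[Si](C)(C)C
F3 | step 10 | methyl (2E)-2-(diisobutylalumanyl)-4,4-dimethoxybut-2-enoate | COC(=O)/C(=C\C(OC)OC)[Al](CC(C)C)CC(C)C
F4 | step 10 | methyl (2Z)-4,4-dimethoxy-2-[(4,4,5,5-tetramethyl-1,3,2-dioxaborolan-2-yl)methyl]but-2-enoate | COC(=O)/C(CB1OC(C)(C)C(C)(C)O1)=C\C(OC)OC
F5 | step 10 | methyl (5Z)-6-[(tert-butyldimethylsilyloxy)methyl]-3-(dimethoxymethyl)-7-(1,3-dioxolan-2-yl)-2-methylidene-4-[(4,4,5,5-tetramethyl-1,3,2-dioxaborolan-2-yl)oxy]hept-5-enoate (anti adduct, configuration as in F6) | O1CCOC1C/C(CO[Si](C)(C)C(C)(C)C)=C/[C@@H](OB2OC(C)(C)C(C)(C)O2)[C@H](C(=C)C(=O)OC)C(OC)OC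
F6 | step 10 | (4S,5R)-4-(dimethoxymethyl)-5-[(1Z)-3-(tert-butyldimethylsilyloxy)-2-(1,3-dioxolan-2-ylmethyl)prop-1-en-1-yl]-3-methylideneoxolan-2-one | O1CCOC1C/C(CO[Si](C)(C)C(C)(C)C)=C/[C@H]2OC(=O)C(=C)[C@@H]2C(OC)OC
F7 | step 10 | (2R,3S)-2-[(1Z)-3-(tert-butyldimethylsilyloxy)-2-(1,3-dioxolan-2-ylmethyl)prop-1-en-1-yl]-4-methylidene-5-oxooxolane-3-carbaldehyde | O1CCOC1C/C(CO[Si](C)(C)C(C)(C)C)=C/[C@H]2OC(=O)C(=C)[C@@H]2C=O
F8 | step 10 | (4R,5R)-4-[(1S)-3-(chloromethyl)-1-hydroxybut-3-en-1-yl]-5-[(1Z)-3-(tert-butyldimethylsilyloxy)-2-(1,3-dioxolan-2-ylmethyl)prop-1-en-1-yl]-3-methylideneoxolan-2-one | O1CCOC1C/C(CO[Si](C)(C)C(C)(C)C)=C/[C@H]2OC(=O)C(=C)[C@@H]2[C@@H](O)CC(=C)CCl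
F9 | step 1 | (1,3-dioxolan-2-ylmethyl)zinc bromide | Br[Zn]CC1OCCO1
F10 | step 1 | 4-(1,3-dioxolan-2-ylmethyl)furan-2(5H)-one | O=C1C=C(CC2OCCO2)CO1
F11 | step 1 | (2Z)-3-(1,3-dioxolan-2-ylmethyl)-4-hydroxy-N-methoxy-N-methylbut-2-enamide | O1CCOC1C/C(CO)=C/C(=O)N(C)OC
F12 | step 1 | (2Z)-4-[(tert-butyldimethylsilyl)oxy]-3-(1,3-dioxolan-2-ylmethyl)-N-methoxy-N-methylbut-2-enamide | O1CCOC1C/C(CO[Si](C)(C)C(C)(C)C)=C/C(=O)N(C)OC
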